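## Retrosynthetic overview

1. Target 19 ⇐ 8α‑hydroxy ketone 16 + angelic acid 17 (esterification last).
2. 16 ⇐ cyclopropyl ketone 12: the gem‑dimethylcyclopropane of carene is a masked 7β‑isopropenyl group plus a C8 enol (homoconjugate opening, then Rubottom oxidation and selenoxide elimination).
3. Ring A ⇐ C4–C5 bond by an electrochemical cobalt‑hydride 6‑endo radical cyclization of alkene–enone 10 (sets C4, C5, C10).
4. 10 ⇐ photochemical singlet‑oxygen ene reaction of (E)‑alkylidene ketone 8 (sets C1) ⇐ aldol condensation of cis‑caranone 3 with pent‑4‑enal 4.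
5. Ring order: ring B is bought as (+)‑3‑carene 1, ring A is closed second, and the cyclopropane is opened last.

Assumption: decalin compounds use eremophilane numbering (C1–C10 ring carbons, C11–C13 on C7, C14 on C5, C15 on C4), β is the face of the C14 methyl, and the target is the kinetically held trans‑fused (10αH) ketone, so no step after ring closure uses a base that enolises C9 toward C10.

## Route

Step 1
Reactants: 1 (+)-3-carene
Product: 2 car-3-en-5-one
Conditions: t-BuOOH (70% aq), CrO3 (5 mol%), CH2Cl2, 20 °C
Reagents that add atoms: tert-butyl hydroperoxide, CC(C)(C)OO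
Why: Chromium‑catalysed allylic C–H oxidation with a hydroperoxide goes to the ring CH2 that is both allylic and next to the cyclopropane, and no stereocentre is touched.

Step 2
Reactants: 2 car-3-en-5-one
Product: 3 cis-caran-5-one
Conditions: H2 (1 atm), Pd/C (5%), EtOAc, 20 °C
Reagents that add atoms: none
Why: Heterogeneous hydrogenation adds H2 to the face opposite the gem‑dimethylcyclopropane (as in 3‑carene to cis‑carane), so the ring methyl ends cis to the cyclopropane and the new ring C–H lies on the open α face, a relay centre used in step 4.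

Step 3
Reactants: 3 cis-caran-5-one; 4 pent-4-enal
Product: 8 (E)-pentenylidene caranone, via lithium enolate 5 (not isolated), via lithium aldolate 6 (not isolated), via mesylate 7 (not isolated)
Conditions: LiN(iPr)2, THF, −78 °C; 4; MsCl, −78 → 0 °C; DBU, 0 → 20 °C
Reagents that add atoms: none
Why: Directed aldol condensation works because only the CH2 α‑position can enolise (the cyclopropyl α‑H cannot), and E1cB loss of mesylate gives the more stable E‑alkylidene ketone whose geometry later fixes C1.

Step 4
Reactants: 8 (E)-pentenylidene caranone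
Product: 10 (1S)-hydroxypentenyl enone, via hydroperoxide 9 (not isolated)
Conditions: O2, tetraphenylporphyrin (cat.), visible light, CH2Cl2, 0 °C; then PPh3, 0 → 20 °C
Reagents that add atoms: dioxygen, O=O
Why: Schenck ene reaction of singlet oxygen with an s‑cis enone puts oxygen on the β‑carbon (C1) and takes the hydrogen from the ring carbon geminal to the carbonyl; it is suprafacial on the α face, the only face carrying that hydrogen and the one away from the cyclopropane, which on the E‑alkene gives 1S and the endocyclic enone, and PPh3 reduces the hydroperoxide.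

Step 5
Reactants: 10 (1S)-hydroxypentenyl enone
Product: 11 1α-hydroxy-8,11-cyclo-10αH-eremophilan-9-one
Conditions: undivided cell, Zn anode, glassy‑carbon cathode, Co(salen) (10 mol%, achiral ethylenediamine ligand), (CF3)2CHOH (3 equiv), n-Bu4NPF6 (0.1 M), MeCN, constant current, 2.5 F/mol, 20 °C
Reagents that add atoms: none
Why: Proposed new method: cobalt‑electrocatalytic hydrogen‑atom‑transfer 6‑endo radical conjugate cyclization onto a fully substituted enone carbon; cathodic reduction of divalent to monovalent cobalt and protonation by (CF3)2CHOH give a trivalent cobalt hydride that transfers H• to the terminal alkene (Markovnikov, so C15 becomes the methyl and C4 a secondary radical), the C4 radical adds to the enone β‑carbon C5 through a chair transition state (C15 pseudo‑equatorial, the hydrogen‑bonded C1–OH in the enone plane so the tether hangs on the α face) anti to the cyclopropane, which sets C5 (C14 β) and C4 (C15 β), and the α‑keto radical is reduced to the enolate and protonated at C10 from the same open α face (the β face is blocked by the cyclopropane endo‑methyl and C14) to give the trans ring fusion under kinetic control; the closest known reactions are the Fe(acac)3/PhSiH3 reductive alkene–enone coupling and cobalt‑electrocatalytic hydrogen atom transfer to alkenes.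

Step 6
Reactants: 11 1α-hydroxy-8,11-cyclo-10αH-eremophilan-9-one
Product: 12 1α-acetoxy-8,11-cyclo-10αH-eremophilan-9-one
Conditions: Ac2O, pyridine, DMAP (5 mol%), CH2Cl2, 0 → 20 °C
Reagents that add atoms: acetic anhydride, CC(=O)OC(C)=O
Why: Standard acylation of the equatorial secondary alcohol under weakly basic conditions that do not enolise the ketone, so C1 and C10 are untouched.

Step 7
Reactants: 12 1α-acetoxy-8,11-cyclo-10αH-eremophilan-9-one
Product: 13 1α-acetoxy-11-phenylselanyl-9-trimethylsilyloxy-10αH-eremophil-8-ene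
Conditions: PhSeSiMe3 (1.3 equiv), Me3SiOSO2CF3 (10 mol%), CH2Cl2, −78 → −30 °C; Et3N quench
Reagents that add atoms: phenyl trimethylsilyl selenide, C[Si](C)(C)[Se]c1ccccc1
Why: Proposed new method: Lewis‑acid‑catalysed homoconjugate addition of a silyl selenide to a cyclopropyl ketone; the silylated carbonyl opens the C8–C11 bond (the one that overlaps with the carbonyl π system and leads to the tertiary cation), PhSe–SiMe3 captures C11 and passes its silyl group to the next ketone, so the silyl enol ether forms only toward C8 without base and C7 and C10 are untouched; the closest known reactions are the Me3SiI ring opening of cyclopropyl ketones to γ‑iodo silyl enol ethers and the 1,4‑addition of PhSeSiMe3 to enones.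

Step 8
Reactants: 13 1α-acetoxy-11-phenylselanyl-9-trimethylsilyloxy-10αH-eremophil-8-ene
Product: 16 1α-acetoxy-8α-hydroxy-10αH-eremophil-11-en-9-one, via selenoxide silyloxy-epoxide 14 (not isolated), via silyloxy ketone 15 (not isolated)
Conditions: dimethyldioxirane (2.2 equiv), acetone/CH2Cl2, −78 °C; pyridine, −78 → 20 °C; then aq. citric acid, THF
Reagents that add atoms: dimethyldioxirane, CC1(C)OO1
Why: Rubottom oxidation epoxidises the silyl enol ether from the α face (anti to the bulky C7 substituent and to C14), giving 8α‑OH after silyl migration and hydrolysis, and selenoxide syn‑elimination on warming takes a methyl hydrogen rather than the hindered, no longer allylic C7–H, giving the isopropenyl group.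

Step 9
Reactants: 16 1α-acetoxy-8α-hydroxy-10αH-eremophil-11-en-9-one; 17 angelic acid
Product: 19 target, via mixed anhydride 18 (not isolated)
Conditions: 17, 2,4,6-Cl3C6H2COCl, Et3N, PhMe, 20 °C; then 16, 70 °C
Reagents that add atoms: none
Why: Yamaguchi‑type mixed‑anhydride esterification without a nucleophilic catalyst keeps the Z geometry of the angelate and acylates the hindered 8α‑OH without touching a stereocentre; time at 70 °C is kept short to avoid loss of the 1‑acetate and C10 epimerisation.

## Compound list

1 | (+)-3-carene, (1S,6R)-3,7,7-trimethylbicyclo[4.1.0]hept-3-ene | CC1=CC[C@@H]2[C@H](C1)C2(C)C | starting material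
2 | car-3-en-5-one, (1R,6S)-4,7,7-trimethylbicyclo[4.1.0]hept-3-en-2-one | CC1=CC(=O)[C@@H]2[C@H](C1)C2(C)C | intermediate
3 | cis-caran-5-one, (1R,4R,6S)-4,7,7-trimethylbicyclo[4.1.0]heptan-2-one (ring methyl cis to the cyclopropane) | C[C@H]1CC(=O)[C@@H]2[C@H](C1)C2(C)C | intermediate
4 | pent-4-enal | C=CCCC=O | starting material
5 | lithium enolate of 3 (enolate toward the ring CH2) | [Li+].[O-]C1=C[C@H](C)C[C@H]2[C@@H]1C2(C)C | intermediate
6 | lithium aldolate of 3 with 4 (carane centres as in 3, the two new centres a mixture) | C=CCCC([O-])C1C(=O)[C@@H]2[C@H](C[C@H]1C)C2(C)C.[Li+] | intermediate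
7 | methanesulfonate of the aldol (same mixture) | C=CCCC(OS(C)(=O)=O)C1C(=O)[C@@H]2[C@H](C[C@H]1C)C2(C)C | intermediate
8 | (1R,3E,4R,6S)-4,7,7-trimethyl-3-(pent-4-en-1-ylidene)bicyclo[4.1.0]heptan-2-one | C=CCC/C=C1/C(=O)[C@@H]2[C@H](C[C@H]1C)C2(C)C | intermediate
9 | (1R,6S)-3-[(1S)-1-hydroperoxypent-4-en-1-yl]-4,7,7-trimethylbicyclo[4.1.0]hept-3-en-2-one | C=CCC[C@H](OO)C1=C(C)C[C@H]2[C@@H](C1=O)C2(C)C | intermediate
10 | (1R,6S)-3-[(1S)-1-hydroxypent-4-en-1-yl]-4,7,7-trimethylbicyclo[4.1.0]hept-3-en-2-one | C=CCC[C@H](O)C1=C(C)C[C@H]2[C@@H](C1=O)C2(C)C | intermediate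
11 | 1α-hydroxy-8,11-cyclo-10αH-eremophilan-9-one, (1S,4S,5R,7S,8R,10S); trans-decalin, C14 and C15 β, cyclopropane carbon C11 on the β face of C7 and C8 | CC1(C)[C@H]2C[C@@]3(C)[C@H](C(=O)[C@@H]12)[C@@H](O)CC[C@@H]3C | intermediate
12 | 1α-acetoxy-8,11-cyclo-10αH-eremophilan-9-one (acetate of 11) | CC1(C)[C@H]2C[C@@]3(C)[C@H](C(=O)[C@@H]12)[C@@H](OC(C)=O)CC[C@@H]3C | intermediate
13 | 1α-acetoxy-11-(phenylselanyl)-9-(trimethylsilyloxy)-10αH-eremophil-8-ene (7β side chain CMe2SePh) | CC(C)([Se]c1ccccc1)[C@H]1C[C@@]2(C)[C@H](C(O[Si](C)(C)C)=C1)[C@@H](OC(C)=O)CC[C@@H]2C | intermediate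
14 | selenoxide of 13 with 8α,9α-epoxide and 9β-trimethylsilyloxy group (Se configuration unassigned) | CC(C)([Se](=O)c1ccccc1)[C@H]1C[C@@]2(C)[C@H]([C@]3(O[Si](C)(C)C)O[C@H]13)[C@@H](OC(C)=O)CC[C@@H]2C | intermediate
15 | 1α-acetoxy-8α-(trimethylsilyloxy)-10αH-eremophil-11-en-9-one | C=C(C)[C@H]1C[C@@]2(C)[C@H](C(=O)[C@@H]1O[Si](C)(C)C)[C@@H](OC(C)=O)CC[C@@H]2C | intermediate
16 | 1α-acetoxy-8α-hydroxy-10αH-eremophil-11-en-9-one, (1S,4S,5R,7R,8R,10S) | C=C(C)[C@H]1C[C@@]2(C)[C@H](C(=O)[C@@H]1O)[C@@H](OC(C)=O)CC[C@@H]2C | intermediate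
17 | angelic acid, (Z)-2-methylbut-2-enoic acid | C/C=C(/C)C(=O)O | starting material
18 | angelic 2,4,6-trichlorobenzoic anhydride | C/C=C(/C)C(=O)OC(=O)c1c(Cl)cc(Cl)cc1Cl | intermediate
19 | 1α-acetoxy-8α-angeloyloxy-10αH-eremophil-11-en-9-one, (1S,4S,5R,7R,8R,10S), CNP0138236.2 | C=C(C)[C@H]1C[C@@]2(C)[C@H](C(=O)[C@@H]1OC(=O)/C(C)=C\C)[C@@H](OC(C)=O)CC[C@@H]2C | target

## Step count and risks

Total steps: 9. Longest linear sequence: 9 (from (+)-3-carene).

Most likely to fail, first: step 5 (new method). The cobalt hydride may isomerise the terminal alkene instead of cyclising, and the C10 protonation may give some cis‑fused ketone. The fallback sets out from 10 and comes back at 11. It replaces the electrolysis by the established thermal iron‑hydride reductive olefin coupling (Fe(acac)3, PhSiH3, EtOH/ethylene glycol, 60 °C). There the same C4 radical is made from a silane‑derived iron hydride, adds to C5, and the iron enolate is protonated by ethanol. It makes no new compound, F0.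

Second: step 4. The ring hydrogen that must be abstracted is tertiary and may sit poorly aligned, so the ene reaction may be slow or unselective. The fallback sets out from 3 and comes back at 10. A syn‑selective zirconium‑enolate aldol of 3 with 4 (LiN(iPr)2, then Cp2ZrCl2, THF, −78 °C, aldehyde on the α face) gives the syn β‑hydroxy ketone F1 with the 1S carbinol. TESOTf and 2,6‑lutidine give the triethylsilyl ether F2. LiN(iPr)2 and then PhSeCl give the α‑phenylselanyl ketone F3 with selenium on the α face. H2O2 and pyridine bring about selenoxide syn‑elimination toward the cis ring C–H, away from the oxygenated carbon, to give the enone silyl ether F4. AcOH/THF/H2O removes the silyl group to give 10.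

Third: step 7 (new method). The silyl selenide may fail to open the ring, or the cation may lose a proton instead of being captured. The fallback sets out from 12 and comes back at 16. Aqueous HClO4 in THF at 0 °C opens the cyclopropyl ketone by homoconjugate addition of water to the tertiary alcohol F5. Burgess reagent in benzene at 50 °C dehydrates it by syn‑elimination to the isopropenyl ketone F6. LiN(SiMe3)2 with Me3SiCl present (THF, −78 °C) gives the kinetic C8 silyl enol ether F7. Dimethyldioxirane and then citric acid, as in step 8, give 16 by way of 15.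

Further compounds

F0 | step 5 | none | none
F1 | step 4 | syn-aldol, (1R,3R,4R,6S)-3-[(1S)-1-hydroxypent-4-en-1-yl]-4,7,7-trimethylbicyclo[4.1.0]heptan-2-one (side chain on the α face) | C=CCC[C@H](O)[C@@H]1C(=O)[C@@H]2[C@H](C[C@H]1C)C2(C)C
F2 | step 4 | triethylsilyl ether of the syn-aldol | C=CCC[C@H](O[Si](CC)(CC)CC)[C@@H]1C(=O)[C@@H]2[C@H](C[C@H]1C)C2(C)C
F3 | step 4 | α-phenylselanyl ketone (Se on the α face of the ring carbon between the carbonyl and the methyl-bearing carbon) | C=CCC[C@H](O[Si](CC)(CC)CC)[C@@]1([Se]c3ccccc3)C(=O)[C@@H]2[C@H](C[C@H]1C)C2(C)C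
F4 | step 4 | triethylsilyl ether of 10 | C=CCC[C@H](O[Si](CC)(CC)CC)C1=C(C)C[C@H]2[C@@H](C1=O)C2(C)C
F5 | step 7 | 1α-acetoxy-11-hydroxy-10αH-eremophilan-9-one | CC(C)(O)[C@H]1C[C@@]2(C)[C@H](C(=O)C1)[C@@H](OC(C)=O)CC[C@@H]2C
F6 | step 7 | 1α-acetoxy-10αH-eremophil-11-en-9-one | C=C(C)[C@H]1C[C@@]2(C)[C@H](C(=O)C1)[C@@H](OC(C)=O)CC[C@@H]2C
F7 | step 7 | 1α-acetoxy-9-(trimethylsilyloxy)-10αH-eremophila-8,11-diene | C=C(C)[C@H]1C[C@@]2(C)[C@H](C(O[Si](C)(C)C)=C1)[C@@H](OC(C)=O)CC[C@@H]2C
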